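The route rests on cutting both arene bonds of the ring-B dihydropyran, C4a–C4 (aryl–CH2) and C8a–O1 (aryl–O), which sit on adjacent carbons of a hydroquinone-type ring. One palladium/norbornene (Catellani-type) annulation of 2-iodo-1,4-dimethoxybenzene with 4-bromo-2-methylbutan-2-ol alkylates the C–H next to iodine and etherifies the iodine-bearing carbon, giving the chroman in one operation. Oxidative demethylation then gives a chroman quinone, which takes up a ring-A 2-morpholinochromone (from phloroacetophenone) in a Nenitzescu-type benzofuran annulation that builds the benzofuro[2,3-b]chromenone without protecting groups on ring B. Claisen rearrangement of the 7-O-allyl ether and cross-metathesis install the C8 prenyl group.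

Key step: step 5

Assumption: the target is achiral, so no stereocentre has to be set; positions are numbered as in isoflavonoids (chromone O1–C8a, ring B C1'–C6' with C1' on C3 and the furan oxygen on C2') and, for the bicyclic fragments, as in chroman (O1–C8a); compounds 1, 7, 8 and the reagents named are taken as commercial.

Step 1
Reactants: 1 2,4,6-trihydroxyacetophenone
Product: 2 1-[4-(allyloxy)-2,6-dihydroxyphenyl]ethanone
Conditions: allyl bromide (1.0 equiv), K2CO3 (1.0 equiv), acetone, reflux
Reagents that add atoms: allyl bromide, C=CCBr
Why: The 4-OH, para to the acetyl group and not hydrogen-bonded to it, is the most acidic and most accessible phenol, so a Williamson etherification with one equivalent of base should alkylate it in preference to the two chelated ortho hydroxyls.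

Step 2
Reactants: 2 1-[4-(allyloxy)-2,6-dihydroxyphenyl]ethanone
Product: 4 1-[5-(allyloxy)-7-hydroxy-2,2-dimethylchroman-8-yl]ethanone, via C-prenylphenol 3 (not isolated)
Conditions: isoprene (1.2 equiv), 85% H3PO4, xylene, 35 °C
Reagents that add atoms: isoprene, C=CC(C)=C
Why: Acid-catalysed Friedel–Crafts prenylation at the position between OH and O-allyl, followed by closure of the only adjacent free hydroxyl onto the tertiary cation of the prenyl group, is the classical one-pot chroman synthesis from phenols and isoprene, and the allyl ether on O4 forces the ring oxygen to be the one next to the acetyl group.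

Step 3
Reactants: 4 1-[5-(allyloxy)-7-hydroxy-2,2-dimethylchroman-8-yl]ethanone
Product: 5 1-[5-(allyloxy)-7-hydroxy-2,2-dimethylchroman-8-yl]-3-(morpholin-4-yl)propane-1,3-dione
Conditions: LDA (3.3 equiv), THF, −78 to 0 °C; morpholine-4-carbonyl chloride, −78 °C to rt; aq. HCl
Reagents that add atoms: morpholine-4-carbonyl chloride, O=C(Cl)N1CCOCC1
Why: The polyanion formed with excess LDA (phenoxide plus methyl ketone enolate) should be C-acylated by the carbamoyl chloride in a Claisen-type acylation, the established entry to 1-(2-hydroxyaryl)-3-aminopropane-1,3-diones.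

Step 4
Reactants: 5 1-[5-(allyloxy)-7-hydroxy-2,2-dimethylchroman-8-yl]-3-(morpholin-4-yl)propane-1,3-dione
Product: 6 7-(allyloxy)-2-(morpholin-4-yl)chromen-4-one carrying a 2,2-dimethyl-3,4-dihydro-2H-pyran ring fused at C5 (ring O) and C6 (CH2)
Conditions: Tf2O (2 equiv), CH2Cl2, 0 °C to rt; MeOH; aq. NaHCO3
Reagents that add atoms: none
Why: Tf2O should activate the amide oxygen to an iminium triflate that the ortho phenol attacks, and loss of triflate gives the 2-aminochromone (Tf2O-mediated cyclodehydration of ortho-hydroxyaryl β-ketoamides).

Step 5
Reactants: 7 2-iodo-1,4-dimethoxybenzene; 8 4-bromo-2-methylbutan-2-ol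
Product: 9 5,8-dimethoxy-2,2-dimethylchroman
Conditions: Pd(OAc)2 (10 mol%), XPhos (20 mol%), norbornene (1 equiv), Cs2CO3 (3 equiv), toluene, 100 °C
Reagents that add atoms: none
Why: Proposed new method: zerovalent palladium should insert into the C–I bond of 7, norbornene carbopalladation and palladation of the only ortho C–H (C3, next to the C4 methoxy oxygen) should give the aryl–norbornyl palladacycle, and oxidative addition of the primary C–Br bond of 8 to this divalent palladium centre followed by C(sp2)–C(sp3) reductive elimination from tetravalent palladium should form the aryl–CH2 bond. With both ortho positions then substituted, β-carbon elimination should expel norbornene, the cesium alkoxide of the tertiary alcohol should bind the arylpalladium halide, and C–O reductive elimination should form the aryl–O bond. The closest known reaction types are the palladium/norbornene ortho-alkylation with ipso C–N closure by N-protected bromoalkylamines (indolines and tetrahydroquinolines), the corresponding annulation with epoxides that ends in ipso C–O closure to 2,3-dihydrobenzofurans, and the palladium-catalysed intramolecular etherification of aryl halides by tertiary alcohols. The dihydropyran ring closes by C–O reductive elimination from a seven-membered aryl(alkoxo)palladium chelate, which gives the six-membered ring fused at the former C2–C3 bond of 7. No stereocenter is formed. The step needs ortho-alkylation before ipso termination, a single alkylation, and O- rather than H-termination; these are secured by the norbornene relay, by the C1 methoxy group of 7 (ortho effect, only one ortho C–H), and by the tertiary alkoxide, which has no hydrogen on its carbinol carbon for β-hydride elimination.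

Step 6
Reactants: 9 5,8-dimethoxy-2,2-dimethylchroman
Product: 10 2,2-dimethylchroman-5,8-dione
Conditions: (NH4)2Ce(NO3)6 (2.5 equiv), MeCN/H2O, 0 °C
Reagents that add atoms: water, O
Why: Oxidative demethylation of a para-dimethoxyarene by (NH4)2Ce(NO3)6 proceeds through the arene radical cation, ipso attack of water and loss of methanol, so the para pair of methoxy groups should give the 1,4-quinone while the ring ether oxygen remains as a vinylogous ester.

Step 7
Reactants: 6 the 2-morpholinochromone of step 4; 10 2,2-dimethylchroman-5,8-dione
Product: 12 7-(allyloxy)-5'-hydroxycoumaronochromone (benzofuro[2,3-b]chromen-11-one core) carrying 2,2-dimethyldihydropyran rings at C5(O)/C6(CH2) and C4'(O)/C3'(CH2), via hydroquinone adduct 11 (not isolated)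
Conditions: AcOH, CF3CO2H (0.2 equiv), 50 °C, argon
Reagents that add atoms: none
Why: Proposed new method: the push–pull enaminone carbon C3 of 6 should add in conjugate fashion to C6 of quinone 10 (β to the C8 carbonyl, which is not deactivated by the ring oxygen, whereas C7 is β to the vinylogous-ester carbonyl C5), tautomerisation gives hydroquinone 11, and its C5 hydroxyl next to the new C–C bond should attack the acid-activated C2 iminium carbon (5-exo-trig) and expel morpholine to aromatise the furan, so that the quinone oxidation level pays for the C2–O bond and the hydroxyl para to the furan oxygen stays free; the closest known reaction type is the Nenitzescu-type synthesis of 5-hydroxybenzofurans from tertiary enaminones and 1,4-benzoquinones, together with the related annulation of cyclic 1,3-dicarbonyl compounds with quinones.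

Step 8
Reactants: 12 the 7-O-allyl coumaronochromone of step 7
Product: 13 8-allyl-7,5'-dihydroxycoumaronochromone carrying the same two 2,2-dimethyldihydropyran rings
Conditions: PhNEt2, 200 °C, sealed tube
Reagents that add atoms: none
Why: The aromatic Claisen rearrangement ([3,3]-sigmatropic shift, then tautomerisation) should deliver the allyl group to C8, the only free ortho position of the 7-O-allyl ether, because C6 carries the dihydropyran CH2.

Step 9
Reactants: 13 the 8-allyl phenol of step 8
Product: 14 target CNP0081329.0 (8-prenyl-7,5'-dihydroxycoumaronochromone with 2,2-dimethyldihydropyran rings at C5(O)/C6 and C4'(O)/C3')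
Conditions: second-generation Grubbs catalyst (5 mol%), 2-methyl-2-butene/CH2Cl2, 40 °C, sealed tube
Reagents that add atoms: 2-methyl-2-butene, CC=C(C)C
Why: Olefin cross-metathesis of the terminal allyl group with excess 2-methyl-2-butene should exchange the CH2 terminus for an isopropylidene group and release propene, a standard acid-free way to turn an ortho-allylphenol into an ortho-prenylphenol.

Compound list
1 | 2,4,6-trihydroxyacetophenone | CC(=O)c1c(O)cc(O)cc1O | starting material
2 | 1-[4-(allyloxy)-2,6-dihydroxyphenyl]ethanone | CC(=O)c1c(O)cc(OCC=C)cc1O | intermediate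
3 | 1-[4-(allyloxy)-2,6-dihydroxy-3-(3-methylbut-2-en-1-yl)phenyl]ethanone (C-prenylphenol, forms and reacts on in step 2) | CC(=O)c1c(O)cc(OCC=C)c(CC=C(C)C)c1O | intermediate
4 | 1-[5-(allyloxy)-7-hydroxy-2,2-dimethylchroman-8-yl]ethanone | CC(=O)c1c(O)cc(OCC=C)c2CCC(C)(C)Oc12 | intermediate
5 | 1-[5-(allyloxy)-7-hydroxy-2,2-dimethylchroman-8-yl]-3-(morpholin-4-yl)propane-1,3-dione | O=C(CC(=O)N1CCOCC1)c1c(O)cc(OCC=C)c2CCC(C)(C)Oc12 | intermediate
6 | 7-(allyloxy)-2-(morpholin-4-yl)chromen-4-one with a 2,2-dimethyl-3,4-dihydro-2H-pyran ring fused at C5 (ring O) and C6 (CH2) | O=c1cc(N2CCOCC2)oc2cc(OCC=C)c3CCC(C)(C)Oc3c12 | intermediate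
7 | 2-iodo-1,4-dimethoxybenzene | COc1ccc(OC)c(I)c1 | starting material
8 | 4-bromo-2-methylbutan-2-ol | CC(C)(O)CCBr | starting material
9 | 5,8-dimethoxy-2,2-dimethylchroman | COc1ccc(OC)c2c1CCC(C)(C)O2 | intermediate
10 | 2,2-dimethylchroman-5,8-dione (2,2-dimethyl-3,4-dihydro-2H-chromene-5,8-dione) | O=C1C=CC(=O)C2=C1CCC(C)(C)O2 | intermediate
11 | 3-(5,8-dihydroxy-2,2-dimethylchroman-6-yl) derivative of 6 (hydroquinone adduct, forms and reacts on in step 7) | O=c1c(-c2cc(O)c3OC(C)(C)CCc3c2O)c(N2CCOCC2)oc2cc(OCC=C)c3CCC(C)(C)Oc3c12 | intermediate
12 | 7-(allyloxy)-5'-hydroxycoumaronochromone with 2,2-dimethyldihydropyran rings at C5(O)/C6(CH2) and C4'(O)/C3'(CH2) | O=c1c2c(oc3c4CCC(C)(C)Oc4c(O)cc23)oc2cc(OCC=C)c3CCC(C)(C)Oc3c12 | intermediate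
13 | 8-allyl-7,5'-dihydroxycoumaronochromone with the same two dihydropyran rings | O=c1c2c(oc3c4CCC(C)(C)Oc4c(O)cc23)oc2c(CC=C)c(O)c3CCC(C)(C)Oc3c12 | intermediate
14 | CNP0081329.0, 8-(3-methylbut-2-en-1-yl)-7,5'-dihydroxycoumaronochromone with the same two dihydropyran rings | CC(C)=CCc1c(O)c2c(c3c(=O)c4c(oc13)oc1c3c(c(O)cc14)OC(C)(C)CC3)OC(C)(C)CC2 | target

Total step count: 9. Longest linear sequence: 7 steps (steps 1, 2, 3, 4, 7, 8, 9); the ring-B branch (steps 5 and 6) joins at step 7.

Steps most likely to fail

Step 5 (Proposed new method). Palladation of the C–H that is flanked by the C4 methoxy group may be slow, so that the aryl–norbornyl palladium intermediate is diverted into norbornene-containing by-products. The final C–O reductive elimination may also lose to protodepalladation. The bromo alcohol may be consumed by base before it reaches the palladacycle. The fallback builds the aryl–O bond first and the aryl–C bond by a sigmatropic shift. Setting out from 7, copper-catalysed hydroxylation (CuI, 1,10-phenanthroline, KOH, DMSO/H2O, 100 °C) should give 2,5-dimethoxyphenol F1. O-Alkylation with 3-chloro-3-methylbut-1-yne (K2CO3, KI, CuCl2 cat., acetone, reflux) should give 1,4-dimethoxy-2-[(2-methylbut-3-yn-2-yl)oxy]benzene F2. Heating in PhNEt2 at 190 °C (propargyl Claisen rearrangement, 1,5-hydrogen shift, oxa-6π electrocyclisation at the only free ortho position) should give 5,8-dimethoxy-2,2-dimethyl-2H-chromene F3. Hydrogenation (H2, Pd/C, EtOAc) returns to the route at 9.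

Step 7 (Proposed new method). The enaminone carbon may add too slowly to the electron-rich quinone. The hydroquinone adduct may be reoxidised by unreacted quinone and stall before ring closure. Part of the addition may go to C7 of the quinone. The fallback joins the rings by cross-coupling and closes the furan afterwards. Setting out from 6, iodination (N-iodosuccinimide, MeCN, rt) should give the 3-iodo-2-morpholinochromone F4. Setting out from 10, reduction (Na2S2O4, EtOAc/H2O) should give 2,2-dimethylchroman-5,8-diol F5, and MOMCl with iPr2NEt in CH2Cl2 should give 5,8-bis(methoxymethoxy)-2,2-dimethylchroman F6. Bromination para to the ring oxygen (N-bromosuccinimide, MeCN, 0 °C) should give 6-bromo-5,8-bis(methoxymethoxy)-2,2-dimethylchroman F7. Miyaura borylation (bis(pinacolato)diboron, Pd(dppf)Cl2, KOAc, dioxane, 90 °C) should give the pinacol boronate F8. Suzuki coupling of F8 with F4 (Pd(OAc)2, SPhos, K3PO4, toluene/H2O, 90 °C) should give the 3-aryl-2-morpholinochromone bis-MOM ether F9. HCl in MeOH at 60 °C should remove both MOM groups and return to the route at 11, which closes to 12 under the same acid with loss of morpholine.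

Step 2. A second annulation at the other free position may consume the hydroxyl needed for the chromone, and the acid may cleave or shift the allyl ether. The fallback separates C–C bond formation from ring closure. Setting out from 2, C-alkylation of the phenoxide with prenyl bromide (DBU, THF, rt) should give 3, isolated in this variant. Cycloisomerisation with Amberlyst 15 in toluene at 60 °C returns to the route at 4. This fallback makes no new compound (F0).

Further compounds
F1 | step 5 | 2,5-dimethoxyphenol | COc1ccc(OC)c(O)c1
F2 | step 5 | 1,4-dimethoxy-2-[(2-methylbut-3-yn-2-yl)oxy]benzene | COc1ccc(OC)c(OC(C)(C)C#C)c1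
F3 | step 5 | 5,8-dimethoxy-2,2-dimethyl-2H-chromene | COc1ccc(OC)c2C=CC(C)(C)Oc12
F4 | step 7 | 3-iodo derivative of 6 (7-(allyloxy)-3-iodo-2-(morpholin-4-yl)chromen-4-one with the C5(O)/C6 dihydropyran ring) | O=c1c(I)c(N2CCOCC2)oc2cc(OCC=C)c3CCC(C)(C)Oc3c12
F5 | step 7 | 2,2-dimethylchroman-5,8-diol | Oc1ccc(O)c2c1CCC(C)(C)O2
F6 | step 7 | 5,8-bis(methoxymethoxy)-2,2-dimethylchroman | COCOc1ccc(OCOC)c2c1CCC(C)(C)O2
F7 | step 7 | 6-bromo-5,8-bis(methoxymethoxy)-2,2-dimethylchroman | COCOc1cc(Br)c(OCOC)c2CCC(C)(C)Oc12
F8 | step 7 | 2-[5,8-bis(methoxymethoxy)-2,2-dimethylchroman-6-yl]-4,4,5,5-tetramethyl-1,3,2-dioxaborolane | COCOc1cc(B2OC(C)(C)C(C)(C)O2)c(OCOC)c2CCC(C)(C)Oc12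
F9 | step 7 | 3-[5,8-bis(methoxymethoxy)-2,2-dimethylchroman-6-yl] derivative of 6 | O=c1c(-c2cc(OCOC)c3OC(C)(C)CCc3c2OCOC)c(N2CCOCC2)oc2cc(OCC=C)c3CCC(C)(C)Oc3c12
F0 | step 2 | none | none
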